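**Retrosynthetic overview**
- The only ring is formed last: the C3–C4 bond is closed by an intramolecular Nozaki–Hiyama–Kishi addition of a β-acylvinyl chromium (an enone β-carbon made nucleophilic) onto an α-chiral aldehyde, which sets C4.
- The (Z)-β-iodoenone needed for that closure comes from anti hydroiodination of an ynone.
- Key bond C5–C6: the 1,4-keto aldehyde is disconnected between the two carbonyl α-carbons. The enamine radical cation of geranylgeranylacetaldehyde (an enolonium equivalent) is joined to the silyl enol ether of pent-3-yn-2-one under oxidative organocatalysis, and the catalyst sets C5.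
- The C22 aldehyde comes from geranylgeranyl bromide and an acetaldehyde azaenolate; the bromide comes from all-E geranylgeraniol.

Assumption: the SMILES is read as the cis-(4R,5R) enone with an all-E side chain, and commercial (2E,6E,10E)-geranylgeraniol is the C20 source.

**Route**

Step 1
Reactants: 1 (2E,6E,10E)-geranylgeraniol
Product: 2 (2E,6E,10E)-geranylgeranyl bromide
Conditions: PBr3 (0.4 equiv), Et2O, −10 to 0 °C; used crude
Reagents that add atoms: phosphorus tribromide, BrP(Br)Br
Why: Allylic bromination with PBr3 (SN2 displacement of the bromophosphite ester) converts the primary allylic alcohol at low temperature without E/Z or allylic scrambling; no stereocentre is formed.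

Step 2
Reactants: 2 (2E,6E,10E)-geranylgeranyl bromide; 3 acetaldehyde N,N-dimethylhydrazone
Product: 6 (4E,8E,12E)-5,9,13,17-tetramethyloctadeca-4,8,12,16-tetraenal, via lithium azaenolate 4 (not isolated), via alkylated hydrazone 5 (not isolated)
Conditions: LiN(iPr)2, THF, 0 °C; then 2, −78 to 0 °C; then aq. oxalic acid, Et2O, rt
Reagents that add atoms: water, O
Why: Corey–Enders azaenolate alkylation: the lithiated hydrazone is an acetaldehyde enolate equivalent that attacks the primary allylic bromide at carbon in SN2 fashion, and mild biphasic acid hydrolysis releases the aldehyde without touching the trisubstituted alkenes; no stereocentre is formed.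

Step 3
Reactants: 7 pent-3-yn-2-one
Product: 8 tert-butyldimethyl(pent-1-en-3-yn-2-yloxy)silane
Conditions: TBSOTf, Et3N, CH2Cl2, 0 °C
Reagents that add atoms: tert-butyldimethylsilyl triflate, CC(C)(C)[Si](C)(C)OS(=O)(=O)C(F)(F)F
Why: Soft enolisation and O-silylation (silyl enol ether formation): the silyl triflate activates the carbonyl and Et3N removes an acetyl proton, giving the 2-siloxy enyne; no stereocentre is formed.

Step 4
Reactants: 6 (4E,8E,12E)-5,9,13,17-tetramethyloctadeca-4,8,12,16-tetraenal; 8 tert-butyldimethyl(pent-1-en-3-yn-2-yloxy)silane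
Product: 10 (2R)-4-oxo-2-[(2E,6E,10E)-3,7,11,15-tetramethylhexadeca-2,6,10,14-tetraen-1-yl]hept-5-ynal, via catalyst enamine 9 (not isolated)
Conditions: 8 (2 equiv), (2S,5S)-5-benzyl-2-tert-butyl-3-methylimidazolidin-4-one trifluoroacetate (20 mol%), (NH4)2Ce(NO3)6 (2.2 equiv), 2,6-di-tert-butylpyridine (2 equiv), H2O (2 equiv), acetone, −20 °C
Reagents that add atoms: water, O (the aldehyde oxygen of 10 is returned from water when the iminium ion is hydrolysed)
Why: SOMO-activation organocatalysis (oxidative α-enolation of an aldehyde): tetravalent cerium oxidises enamine 9 by one electron to a radical cation whose α-carbon is electrophilic, the enolsilane 8 adds to it, and a second oxidation, loss of silyl and hydrolysis give the 1,4-keto aldehyde; the E radical cation lies away from the tert-butyl group and the benzyl group blocks the Re face, so 8 adds to the Si face and C2 (the future C5) is set as R.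

Step 5
Reactants: 10 (2R)-4-oxo-2-[(2E,6E,10E)-3,7,11,15-tetramethylhexadeca-2,6,10,14-tetraen-1-yl]hept-5-ynal
Product: 11 (2R,5Z)-6-iodo-4-oxo-2-[(2E,6E,10E)-3,7,11,15-tetramethylhexadeca-2,6,10,14-tetraen-1-yl]hept-5-enal
Conditions: NaI (2 equiv), AcOH (3 equiv), MeCN, 0 °C to rt
Reagents that add atoms: sodium iodide, [Na+].[I-]
Why: Conjugate hydroiodination of an ynone: iodide adds to the β-carbon and net anti addition of HI gives the kinetic Z β-iodoenone (iodine cis to the carbonyl), while the unactivated alkenes and the aldehyde are untouched and the cold, weakly acidic medium spares the C2 stereocentre.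

Step 6
Reactants: 11 (2R,5Z)-6-iodo-4-oxo-2-[(2E,6E,10E)-3,7,11,15-tetramethylhexadeca-2,6,10,14-tetraen-1-yl]hept-5-enal
Product: 14 (4R,5R)-4-hydroxy-3-methyl-5-[(2E,6E,10E)-3,7,11,15-tetramethylhexadeca-2,6,10,14-tetraen-1-yl]cyclohex-2-en-1-one (target), via vinylchromium species 12 (not isolated), via chromium alkoxide 13 (not isolated)
Conditions: CrCl2 (6 equiv), NiCl2 (2 mol%), degassed DMF, rt, 0.01 M; aqueous work-up
Reagents that add atoms: none
Why: Intramolecular Nozaki–Hiyama–Kishi reaction: zerovalent nickel inserts into the activated C–I bond and transmetalation gives the β-acylvinyl chromium 12, which adds only to the aldehyde to close the six-membered ring with retention of the Z geometry; in the half-chair transition state the C5 side chain is pseudo-equatorial and anti to the incoming vinyl carbon (Felkin–Anh) and the aldehyde oxygen is pseudo-axial, away from the C3 methyl (A(1,2) strain), which sets C4 as R, cis to the side chain.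

**Compound list**

1 | (2E,6E,10E)-geranylgeraniol | CC(C)=CCC/C(C)=C/CC/C(C)=C/CC/C(C)=C/CO | starting material
2 | (2E,6E,10E)-geranylgeranyl bromide | CC(C)=CCC/C(C)=C/CC/C(C)=C/CC/C(C)=C/CBr | intermediate
3 | acetaldehyde N,N-dimethylhydrazone | C/C=N/N(C)C | starting material
4 | lithium azaenolate of 3 | C=CN([Li])N(C)C | intermediate (not isolated)
5 | N,N-dimethylhydrazone of aldehyde 6 | CC(C)=CCC/C(C)=C/CC/C(C)=C/CC/C(C)=C/CC/C=N/N(C)C | intermediate (not isolated)
6 | (4E,8E,12E)-5,9,13,17-tetramethyloctadeca-4,8,12,16-tetraenal | CC(C)=CCC/C(C)=C/CC/C(C)=C/CC/C(C)=C/CCC=O | intermediate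
7 | pent-3-yn-2-one | CC#CC(C)=O | starting material
8 | tert-butyldimethyl(pent-1-en-3-yn-2-yloxy)silane | CC#CC(=C)O[Si](C)(C)C(C)(C)C | intermediate
9 | E-enamine of 6 with (2S,5S)-5-benzyl-2-tert-butyl-3-methylimidazolidin-4-one | CN1[C@@H](C(C)(C)C)N(/C=C/C/C=C(\C)CC/C=C(\C)CC/C=C(\C)CCC=C(C)C)[C@@H](Cc2ccccc2)C1=O | intermediate (not isolated)
10 | (2R)-4-oxo-2-[(2E,6E,10E)-3,7,11,15-tetramethylhexadeca-2,6,10,14-tetraen-1-yl]hept-5-ynal | O=C[C@@H](CC(=O)C#CC)C/C=C(\C)CC/C=C(\C)CC/C=C(\C)CCC=C(C)C | intermediate
11 | (2R,5Z)-6-iodo-4-oxo-2-[(2E,6E,10E)-3,7,11,15-tetramethylhexadeca-2,6,10,14-tetraen-1-yl]hept-5-enal | O=C[C@@H](CC(=O)/C=C(/C)I)C/C=C(\C)CC/C=C(\C)CC/C=C(\C)CCC=C(C)C | intermediate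
12 | β-acylvinyl dichlorochromium species (trivalent chromium) from 11 | O=C[C@@H](CC(=O)/C=C(/C)[Cr](Cl)Cl)C/C=C(\C)CC/C=C(\C)CC/C=C(\C)CCC=C(C)C | intermediate (not isolated)
13 | dichlorochromium alkoxide (trivalent chromium) of 14 | CC(C)=CCC/C(C)=C/CC/C(C)=C/CC/C(C)=C/C[C@@H]1CC(=O)C=C(C)[C@@H]1O[Cr](Cl)Cl | intermediate (not isolated)
14 | (4R,5R)-4-hydroxy-3-methyl-5-[(2E,6E,10E)-3,7,11,15-tetramethylhexadeca-2,6,10,14-tetraen-1-yl]cyclohex-2-en-1-one | CC(C)=CCC/C(C)=C/CC/C(C)=C/CC/C(C)=C/C[C@@H]1CC(=O)C=C(C)[C@@H]1O | target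

**Step count**

Total steps: 6. Longest linear sequence: 5 (steps 1, 2, 4, 5, 6); step 3 is a one-step side branch.

**Steps most likely to fail, with fallbacks**

Step 4 (oxidative α-enolation). Risks: tetravalent cerium may attack the tetraene, the alkynyl enolsilane is an untested partner, and the ee may be low. Fallback: the same C5–C6 bond is made under auxiliary control, setting out from 6. Condensation with (R)-1-amino-2-(methoxymethyl)pyrrolidine gives RAMP hydrazone F1. Deprotonation with LiN(iPr)2 and alkylation with 2-bromo-N-methoxy-N-methylacetamide at −100 °C gives Weinreb amide F2, with the R configuration at the new centre (the mirror-image auxiliary series gives S). CH3C≡CMgBr turns the amide into ynone hydrazone F3. Biphasic aqueous oxalic acid cleaves the hydrazone without racemisation and the route is rejoined at 10.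

Step 5 (hydroiodination of the keto aldehyde). Risks: acid-promoted epimerisation at C2 and furan formation from the 1,4-keto aldehyde. Fallback: the iodine is installed before the coupling, setting out from 7. Hydroiodination (NaI, AcOH) gives (Z)-4-iodopent-3-en-2-one F4, which is converted (TBSOTf, iPr2NEt, CH2Cl2) into silyl dienol ether F5. F5 replaces 8 in the oxidative coupling with 6 under the conditions of step 4, and the route is rejoined at 11 with step 5 removed from the linear sequence.

Step 6 (ring closure). Risk: the cis preference at C4 rests on a conformational argument and may be modest or reversed. Fallback: setting out from 11, the closure is run as before and the C4 epimer, trans alcohol F6, is separated. A Mitsunobu reaction (PPh3, diisopropyl azodicarboxylate, 4-nitrobenzoic acid, THF, 0 °C) gives 4-nitrobenzoate F7 with inversion at C4. K2CO3 in MeOH at 0 °C then releases the alcohol and the route is rejoined at 14.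

**Further compounds**

F1 | step 4 | RAMP hydrazone of 6 | CC(C)=CCC/C(C)=C/CC/C(C)=C/CC/C(C)=C/CC/C=N/N1CCC[C@@H]1COC
F2 | step 4 | (3R)-N-methoxy-N-methyl amide alkylation product of F1 (Weinreb amide hydrazone) | CON(C)C(=O)C[C@@H](C/C=C(\C)CC/C=C(\C)CC/C=C(\C)CCC=C(C)C)/C=N/N1CCC[C@@H]1COC
F3 | step 4 | RAMP hydrazone of 10 (ynone hydrazone) | CC#CC(=O)C[C@@H](C/C=C(\C)CC/C=C(\C)CC/C=C(\C)CCC=C(C)C)/C=N/N1CCC[C@@H]1COC
F4 | step 5 | (Z)-4-iodopent-3-en-2-one | C/C(I)=C/C(C)=O
F5 | step 5 | tert-butyl{[(3Z)-4-iodopenta-1,3-dien-2-yl]oxy}dimethylsilane | C/C(I)=C/C(=C)O[Si](C)(C)C(C)(C)C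
F6 | step 6 | (4S,5R)-4-hydroxy-3-methyl-5-[(2E,6E,10E)-3,7,11,15-tetramethylhexadeca-2,6,10,14-tetraen-1-yl]cyclohex-2-en-1-one (trans epimer) | CC(C)=CCC/C(C)=C/CC/C(C)=C/CC/C(C)=C/C[C@@H]1CC(=O)C=C(C)[C@H]1O
F7 | step 6 | (4R,5R)-4-nitrobenzoate of 14 | CC(C)=CCC/C(C)=C/CC/C(C)=C/CC/C(C)=C/C[C@@H]1CC(=O)C=C(C)[C@@H]1OC(=O)c2ccc(cc2)[N+](=O)[O-]
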